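U = upper 4-arylflavan-3-ol (rings A, C, B). L = lower flavan-3,4-diol (rings D, F). Ring E = the pyrogallol ring shared by both (E-C1 on U-C4, E-C2 on L-C2, E-C3 H, E-C4 to E-C6 oxygenated).
Retrosynthetic cuts, in order: nine O-benzyl bonds; L-C3–O and L-C4–O (back to the L-C3=C4 alkene); L-C3=C4 (metathesis); L-C2–O1 (allylic etherification); the E-C2 arm back to CH2OH; U-C3–O (hydroboration); U-C4–E-C1 (aryl addition to a flavanone); U-C2–ring B (conjugate addition to a chromone).
Forward: rings A and C come with the chromone. Ring B is added at U-C2 and ring E at U-C4. The E-C2 arm is grown to a cinnamyl carbonate, ring D is attached through O1, and ring F is closed last by metathesis and then oxidised.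
Enabling feature: ring E on L-C2, OH on L-C3 and OH on L-C4 are all-trans, and L-C4 is benzylic with the ring D C7 oxygen para to C4a. An epoxide placed on the L-C3=C4 face remote from ring E and opened by water at L-C4 with inversion therefore gives both carbinols correctly.
Stereochemistry: U-C2 comes from a Rh-catalysed asymmetric conjugate addition, and U-C3 and U-C4 are relayed from it by syn hydroboration anti to ring B. L-C2 comes from an Ir-catalysed asymmetric allylic etherification, and L-C3 and L-C4 are relayed from it in the key step.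

Key step: step 21

Assumption: the sense of induction written for the (S)-diphosphine (step 5) and the (Sa,S,S)-phosphoramidite (step 19) is extrapolated from the parent chromone and cinnamyl carbonate cases; both ligands exist as either antipode, and the other one is used if a model run shows the opposite sense.
Shorthand: U-yl = (2R,3S,4S)-3,7-bis(benzyloxy)-2-[3,4,5-tris(benzyloxy)phenyl]chroman-4-yl.

Step 1
Reactants: 1 5-bromo-1,2,3-trimethoxybenzene
Product: 2 5-bromobenzene-1,2,3-triol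
Conditions: BBr3, CH2Cl2, −78 °C → rt; then H2O
Reagents that add atoms: none
Why: Lewis-acid aryl methyl ether cleavage, in which boron binds each methoxy oxygen and bromide removes the methyl group by SN2 while the aryl bromide stays inert.

Step 2
Reactants: 2 5-bromobenzene-1,2,3-triol
Product: 3 5-bromo-1,2,3-tris(benzyloxy)benzene
Conditions: BnBr, K2CO3, DMF, 60 °C, argon
Reagents that add atoms: benzyl bromide, BrCc1ccccc1
Why: Williamson ether synthesis on all three phenoxides, run without air because the pyrogallol anion oxidises easily.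

Step 3
Reactants: 3 5-bromo-1,2,3-tris(benzyloxy)benzene
Product: 6 [3,4,5-tris(benzyloxy)phenyl]boronic acid, via aryllithium 4 (not isolated), via lithium aryltriisopropoxyborate 5 (not isolated)
Conditions: n-BuLi, THF, −78 °C; B(OiPr)3, −78 °C → rt; 1 M HCl
Reagents that add atoms: triisopropyl borate, CC(C)OB(OC(C)C)OC(C)C; water, O
Why: Bromine–lithium exchange followed by electrophilic borylation and hydrolysis, the exchange at −78 °C being faster than benzylic deprotonation of the benzyl ethers.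

Step 4
Reactants: 7 7-hydroxychromone
Product: 8 7-(benzyloxy)chromone
Conditions: BnBr, K2CO3, acetone, reflux
Reagents that add atoms: benzyl bromide, BrCc1ccccc1
Why: Williamson ether synthesis on the only acidic OH.

Step 5
Reactants: 8 7-(benzyloxy)chromone; 6 [3,4,5-tris(benzyloxy)phenyl]boronic acid
Product: 9 (2S)-7-(benzyloxy)-2-[3,4,5-tris(benzyloxy)phenyl]chroman-4-one
Conditions: [Rh(OH)(cod)]2 (1.5 mol %), (S)-MeO-F12-BIPHEP (3.3 mol %), CH2Cl2–H2O, rt
Reagents that add atoms: none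
Why: Hayashi–Miyaura asymmetric 1,4-addition to a chromone, in which the aryl-rhodium complex of the electron-poor atropisomeric diphosphine inserts C2=C3 on one face and sets U-C2 as S in the flavanone (the geometry called 2R once C3 bears oxygen), under neutral conditions that should avoid ring opening to the chalcone.

Step 6
Reactants: 10 methyl gallate
Product: 11 methyl 3,4,5-tris(benzyloxy)benzoate
Conditions: BnBr, K2CO3, DMF, 60 °C
Reagents that add atoms: benzyl bromide, BrCc1ccccc1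
Why: Williamson ether synthesis on the three phenols, with the methyl ester untouched by carbonate base.

Step 7
Reactants: 11 methyl 3,4,5-tris(benzyloxy)benzoate
Product: 12 [3,4,5-tris(benzyloxy)phenyl]methanol
Conditions: LiAlH4, THF, 0 °C → rt; aq. NaOH work-up
Reagents that add atoms: none
Why: Hydride reduction of an ester to the primary alcohol, to which benzyl ethers are inert.

Step 8
Reactants: 12 [3,4,5-tris(benzyloxy)phenyl]methanol
Product: 13 [2-bromo-3,4,5-tris(benzyloxy)phenyl]methanol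
Conditions: NBS (1.0 equiv), CH2Cl2, 0 °C, dark
Reagents that add atoms: N-bromosuccinimide, O=C1CCC(=O)N1Br
Why: Electrophilic aromatic bromination at one of the two equivalent free positions, each ortho and para to an alkoxy group, while the unactivated benzyl phenyl rings do not compete.

Step 9
Reactants: 13 [2-bromo-3,4,5-tris(benzyloxy)phenyl]methanol
Product: 14 {[2-bromo-3,4,5-tris(benzyloxy)benzyl]oxy}triisopropylsilane
Conditions: TIPSCl, imidazole, DMF, rt
Reagents that add atoms: triisopropylsilyl chloride, CC(C)[Si](Cl)(C(C)C)C(C)C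
Why: Silyl ether formation; the bulky triisopropylsilyl group should resist oxygen-to-carbon silyl migration in the ortho-lithiated arene and should survive the mild acid, peroxide and hydride bases that follow.

Step 10
Reactants: 14 {[2-bromo-3,4,5-tris(benzyloxy)benzyl]oxy}triisopropylsilane; 9 (2S)-7-(benzyloxy)-2-[3,4,5-tris(benzyloxy)phenyl]chroman-4-one
Product: 18 (2S)-7-(benzyloxy)-2-[3,4,5-tris(benzyloxy)phenyl]-4-{2,3,4-tris(benzyloxy)-6-[(triisopropylsilyloxy)methyl]phenyl}-2H-chromene, via ring E aryllithium 15 (not isolated), via ring E arylcerium dichloride 16 (not isolated), via tertiary C4 carbinol 17 (not isolated)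
Conditions: 14, n-BuLi, THF, −78 °C; anhydrous CeCl3, −78 °C; 9, −78 → −30 °C; H2O quench; crude carbinol, PPTS (cat.), toluene, 50 °C, dark
Reagents that add atoms: none
Why: Organocerium 1,2-addition, whose low basicity favours carbonyl attack over enolisation of the flavanone, followed by E1 dehydration of the doubly benzylic para-alkoxy-activated carbinol, which can lose a proton only from C3 and leaves U-C2 untouched.

Step 11
Reactants: 18 the (2S)-4-aryl-2H-chromene of step 10
Product: 20 (2R,3S,4S)-7-(benzyloxy)-2-[3,4,5-tris(benzyloxy)phenyl]-4-{2,3,4-tris(benzyloxy)-6-[(triisopropylsilyloxy)methyl]phenyl}chroman-3-ol, via C3 alkylborane 19 (not isolated)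
Conditions: BH3·THF, THF, 0 °C → rt; then 3 M NaOH, 30 % H2O2, 0 °C → rt
Reagents that add atoms: hydrogen peroxide, OO
Why: Hydroboration–oxidation, in which borane adds syn with boron on the less substituted C3 and from the face opposite ring B, so that after retentive oxidation U-C3–OH is trans to ring B and the hydrogen delivered to U-C4 on the same face leaves ring E trans to the hydroxyl.

Step 12
Reactants: 20 the (2R,3S,4S)-chroman-3-ol of step 11
Product: 21 {[3,4,5-tris(benzyloxy)-2-(U-yl)benzyl]oxy}triisopropylsilane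
Conditions: NaH, BnBr, tetrabutylammonium iodide (cat.), DMF, 0 °C → rt
Reagents that add atoms: benzyl bromide, BrCc1ccccc1
Why: Williamson ether synthesis on the secondary alkoxide, the usual 3-O-benzylation of flavan-3-ols, which prevents later lactol or oxa-Michael closure onto the E-C2 arm.

Step 13
Reactants: 21 {[3,4,5-tris(benzyloxy)-2-(U-yl)benzyl]oxy}triisopropylsilane
Product: 22 [3,4,5-tris(benzyloxy)-2-(U-yl)phenyl]methanol
Conditions: TBAF, THF, 0 °C → rt
Reagents that add atoms: none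
Why: Fluoride-induced desilylation driven by Si–F bond formation, orthogonal to the eight benzyl ethers.

Step 14
Reactants: 22 [3,4,5-tris(benzyloxy)-2-(U-yl)phenyl]methanol
Product: 24 ethyl (E)-3-[3,4,5-tris(benzyloxy)-2-(U-yl)phenyl]acrylate, via aldehyde 23 (not isolated)
Conditions: activated MnO2, Ph3P=CHCO2Et, toluene, 80 °C
Reagents that add atoms: ethyl (triphenylphosphoranylidene)acetate, CCOC(=O)C=P(c1ccccc1)(c1ccccc1)c1ccccc1
Why: Tandem benzylic oxidation–Wittig olefination, in which the aldehyde is trapped as it forms by the stabilised ylide, which should give the E-enoate.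

Step 15
Reactants: 24 ethyl (E)-3-[3,4,5-tris(benzyloxy)-2-(U-yl)phenyl]acrylate
Product: 25 (E)-3-[3,4,5-tris(benzyloxy)-2-(U-yl)phenyl]prop-2-en-1-ol
Conditions: DIBAL-H (2.5 equiv), CH2Cl2, −78 °C; aq. potassium sodium tartrate
Reagents that add atoms: none
Why: 1,2-Reduction of an enoate to the allylic alcohol with retention of the E geometry.

Step 16
Reactants: 25 (E)-3-[3,4,5-tris(benzyloxy)-2-(U-yl)phenyl]prop-2-en-1-ol
Product: 26 (E)-3-[3,4,5-tris(benzyloxy)-2-(U-yl)phenyl]allyl methyl carbonate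
Conditions: ClCO2Me, pyridine, CH2Cl2, 0 °C
Reagents that add atoms: methyl chloroformate, COC(=O)Cl
Why: O-Acylation of the primary allylic alcohol, which installs the leaving group used in iridium allyl chemistry.

Step 17
Reactants: 27 2,4-dihydroxybenzaldehyde
Product: 28 4-(benzyloxy)-2-hydroxybenzaldehyde
Conditions: BnBr (1.05 equiv), NaHCO3, MeCN, 80 °C
Reagents that add atoms: benzyl bromide, BrCc1ccccc1
Why: Regioselective Williamson ether synthesis, since the 2-OH is hydrogen-bonded to the formyl group and a weak base ionises only the 4-OH.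

Step 18
Reactants: 28 4-(benzyloxy)-2-hydroxybenzaldehyde
Product: 29 5-(benzyloxy)-2-vinylphenol
Conditions: MePPh3Br (2.5 equiv), KOtBu (2.5 equiv), THF, 0 °C → rt
Reagents that add atoms: methyltriphenylphosphonium bromide, C[P+](c1ccccc1)(c1ccccc1)c1ccccc1.[Br-]
Why: Wittig methylenation, with the extra equivalent of base carrying the free phenol through as its phenoxide.

Step 19
Reactants: 26 (E)-3-[3,4,5-tris(benzyloxy)-2-(U-yl)phenyl]allyl methyl carbonate; 29 5-(benzyloxy)-2-vinylphenol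
Product: 31 4-(benzyloxy)-2-{(1S)-1-[3,4,5-tris(benzyloxy)-2-(U-yl)phenyl]allyloxy}-1-vinylbenzene, via lithium phenoxide 30 (not isolated)
Conditions: 29 (2 equiv), n-BuLi, THF, 0 °C; then 26, [Ir(cod)Cl]2 (4 mol %), (Sa,S,S)-N,N-bis[1-(2-methoxyphenyl)ethyl]dinaphtho[2,1-d:1',2'-f][1,3,2]dioxaphosphepin-4-amine (8 mol %, pre-activated with n-PrNH2), THF, 50 °C
Reagents that add atoms: none
Why: Iridium-catalysed asymmetric allylic etherification, in which the cyclometalated phosphoramidite complex ionises the linear carbonate to an η3-allyl species that the phenoxide attacks at the aryl-bearing terminus, the ligand (the o-anisyl variant suited to ortho-substituted cinnamyl substrates) fixing L-C2 as S by catalyst control.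

Step 20
Reactants: 31 the (1S)-branched aryl allyl ether of step 19
Product: 32 (2S)-7-(benzyloxy)-2-[3,4,5-tris(benzyloxy)-2-(U-yl)phenyl]-2H-chromene (nonabenzyl flav-3-ene; S at L-C2 only because ring E outranks the sp2 C3; same geometry as 2R in the diol)
Conditions: second-generation Grubbs catalyst RuCl2(=CHPh)(H2IMes)(PCy3) (5 mol %), CH2Cl2 (0.005 M), 40 °C
Reagents that add atoms: none
Why: Ring-closing metathesis of a styrene with an allylic vinyl group, the standard closure of 2H-chromenes, driven by loss of ethene and leaving L-C2 untouched.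

Step 21
Reactants: 32 the nonabenzyl (2S)-flav-3-ene of step 20
Product: 34 (2R,3S,4R)-7-(benzyloxy)-2-[3,4,5-tris(benzyloxy)-2-(U-yl)phenyl]chroman-3,4-diol, via anti epoxide 33 (not isolated)
Conditions: dimethyldioxirane (1.2 equiv, solution in acetone), acetone–CH2Cl2–aq. phosphate buffer pH 7.5 (8:2:1), −20 → 0 °C, dark
Reagents that add atoms: dimethyldioxirane, CC1(C)OO1; water, O
Why: Dimethyldioxirane transfers one oxygen atom to the electron-rich cis-styrenyl L-C3=C4 bond through a concerted spiro transition state, and the water present solvolyses the labile benzylic epoxide 33 in the same flask; the closest known reaction type is dioxirane or peracid epoxidation of 2H-chromenes and flav-3-enes with in situ hydrolysis to trans-3,4-diols. The only ring closed is the transient oxirane, made by suprafacial [2+1] oxygen-atom transfer and reopened at once, so no new ring remains in 34. L-C3 is controlled by L-C2, because ring E, made bulky by the U unit on its ortho carbon E-C1, blocks its own face of ring F and the oxygen should arrive anti to it, ending 2,3-trans. L-C4 is controlled by the epoxide itself, because the C4–O bond, weakened by the para benzyloxy group of ring D, breaks while the departing oxygen still shields its face, so water should enter with inversion and give the 3,4-trans carbinol. The step needs chemoselectivity for the alkene over the benzyl ethers and electron-rich arenes, secured by the far higher nucleophilicity of this enol-ether-like styrene at low temperature with about one equivalent of oxidant, and opening at C4 rather than C3, secured by benzylic and para-oxygen stabilisation. The neutral buffer is there to suppress a free C4 cation (loss of anti selectivity, hydride shift to the 3-ketone) and re-ionisation of the product carbinol, so the outcome rests on kinetic anti opening and not on equilibration.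

Step 22
Reactants: 34 the nonabenzyl diol of step 21
Product: 35 (2R,3S,4R)-2-{3,4,5-trihydroxy-2-[(2R,3S,4S)-3,7-dihydroxy-2-(3,4,5-trihydroxyphenyl)chroman-4-yl]phenyl}chroman-3,4,7-triol (target)
Conditions: H2 (1 atm), Pd(OH)2/C, THF–MeOH–aq. phosphate buffer pH 7, rt; filtration under argon
Reagents that add atoms: none
Why: Catalytic hydrogenolysis of eight aryl benzyl ethers and one alkyl benzyl ether, as in the global debenzylation of proanthocyanidins, kept strictly neutral and stopped at full debenzylation so that acid-assisted cleavage of the L-C4 hydroxyl should not set in.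

Compound list
1 | 5-bromo-1,2,3-trimethoxybenzene | COc1cc(Br)cc(OC)c1OC | starting material
2 | 5-bromobenzene-1,2,3-triol | Oc1cc(Br)cc(O)c1O | intermediate
3 | 5-bromo-1,2,3-tris(benzyloxy)benzene | Brc1cc(OCc9ccccc9)c(OCc9ccccc9)c(OCc9ccccc9)c1 | intermediate
4 | 3,4,5-tris(benzyloxy)phenyllithium | [Li]c1cc(OCc9ccccc9)c(OCc9ccccc9)c(OCc9ccccc9)c1 | intermediate
5 | lithium [3,4,5-tris(benzyloxy)phenyl]triisopropoxyborate | [Li+].CC(C)O[B-](OC(C)C)(OC(C)C)c1cc(OCc9ccccc9)c(OCc9ccccc9)c(OCc9ccccc9)c1 | intermediate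
6 | [3,4,5-tris(benzyloxy)phenyl]boronic acid | OB(O)c1cc(OCc9ccccc9)c(OCc9ccccc9)c(OCc9ccccc9)c1 | intermediate
7 | 7-hydroxychromone | O=c1ccoc2cc(O)ccc12 | starting material
8 | 7-(benzyloxy)chromone | O=c1ccoc2cc(OCc9ccccc9)ccc12 | intermediate
9 | (2S)-7-(benzyloxy)-2-[3,4,5-tris(benzyloxy)phenyl]chroman-4-one | C(c9ccccc9)Oc1ccc2c(c1)O[C@H](c1cc(OCc9ccccc9)c(OCc9ccccc9)c(OCc9ccccc9)c1)CC2=O | intermediate
10 | methyl gallate | COC(=O)c1cc(O)c(O)c(O)c1 | starting material
11 | methyl 3,4,5-tris(benzyloxy)benzoate | COC(=O)c1cc(OCc9ccccc9)c(OCc9ccccc9)c(OCc9ccccc9)c1 | intermediate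
12 | [3,4,5-tris(benzyloxy)phenyl]methanol | OCc1cc(OCc9ccccc9)c(OCc9ccccc9)c(OCc9ccccc9)c1 | intermediate
13 | [2-bromo-3,4,5-tris(benzyloxy)phenyl]methanol | OCc1cc(OCc9ccccc9)c(OCc9ccccc9)c(OCc9ccccc9)c1Br | intermediate
14 | {[2-bromo-3,4,5-tris(benzyloxy)benzyl]oxy}triisopropylsilane | CC(C)[Si](C(C)C)(C(C)C)OCc1cc(OCc9ccccc9)c(OCc9ccccc9)c(OCc9ccccc9)c1Br | intermediate
15 | 2,3,4-tris(benzyloxy)-6-[(triisopropylsilyloxy)methyl]phenyllithium | [Li]c1c(CO[Si](C(C)C)(C(C)C)C(C)C)cc(OCc9ccccc9)c(OCc9ccccc9)c1OCc9ccccc9 | intermediate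
16 | dichloro{2,3,4-tris(benzyloxy)-6-[(triisopropylsilyloxy)methyl]phenyl}cerium | Cl[Ce](Cl)c1c(CO[Si](C(C)C)(C(C)C)C(C)C)cc(OCc9ccccc9)c(OCc9ccccc9)c1OCc9ccccc9 | intermediate
17 | (2S)-7-(benzyloxy)-2-[3,4,5-tris(benzyloxy)phenyl]-4-{2,3,4-tris(benzyloxy)-6-[(triisopropylsilyloxy)methyl]phenyl}chroman-4-ol (C4 epimers, centre erased in the same step) | C(c9ccccc9)Oc1ccc2c(c1)O[C@H](c1cc(OCc9ccccc9)c(OCc9ccccc9)c(OCc9ccccc9)c1)CC2(O)c1c(CO[Si](C(C)C)(C(C)C)C(C)C)cc(OCc9ccccc9)c(OCc9ccccc9)c1OCc9ccccc9 | intermediate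
18 | (2S)-7-(benzyloxy)-2-[3,4,5-tris(benzyloxy)phenyl]-4-{2,3,4-tris(benzyloxy)-6-[(triisopropylsilyloxy)methyl]phenyl}-2H-chromene | C(c9ccccc9)Oc1ccc2c(c1)O[C@H](c1cc(OCc9ccccc9)c(OCc9ccccc9)c(OCc9ccccc9)c1)C=C2c1c(CO[Si](C(C)C)(C(C)C)C(C)C)cc(OCc9ccccc9)c(OCc9ccccc9)c1OCc9ccccc9 | intermediate
19 | C3 alkylborane of 18 (BH2 on U-C3 trans to ring B, H on U-C4 cis to boron) | C(c9ccccc9)Oc1ccc2c(c1)O[C@H](c1cc(OCc9ccccc9)c(OCc9ccccc9)c(OCc9ccccc9)c1)[C@@H](B)[C@@H]2c1c(CO[Si](C(C)C)(C(C)C)C(C)C)cc(OCc9ccccc9)c(OCc9ccccc9)c1OCc9ccccc9 | intermediate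
20 | (2R,3S,4S)-7-(benzyloxy)-2-[3,4,5-tris(benzyloxy)phenyl]-4-{2,3,4-tris(benzyloxy)-6-[(triisopropylsilyloxy)methyl]phenyl}chroman-3-ol | C(c9ccccc9)Oc1ccc2c(c1)O[C@H](c1cc(OCc9ccccc9)c(OCc9ccccc9)c(OCc9ccccc9)c1)[C@@H](O)[C@@H]2c1c(CO[Si](C(C)C)(C(C)C)C(C)C)cc(OCc9ccccc9)c(OCc9ccccc9)c1OCc9ccccc9 | intermediate
21 | {[3,4,5-tris(benzyloxy)-2-(U-yl)benzyl]oxy}triisopropylsilane | C(c9ccccc9)Oc1ccc2c(c1)O[C@H](c1cc(OCc9ccccc9)c(OCc9ccccc9)c(OCc9ccccc9)c1)[C@@H](OCc9ccccc9)[C@@H]2c1c(CO[Si](C(C)C)(C(C)C)C(C)C)cc(OCc9ccccc9)c(OCc9ccccc9)c1OCc9ccccc9 | intermediate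
22 | [3,4,5-tris(benzyloxy)-2-(U-yl)phenyl]methanol | C(c9ccccc9)Oc1ccc2c(c1)O[C@H](c1cc(OCc9ccccc9)c(OCc9ccccc9)c(OCc9ccccc9)c1)[C@@H](OCc9ccccc9)[C@@H]2c1c(CO)cc(OCc9ccccc9)c(OCc9ccccc9)c1OCc9ccccc9 | intermediate
23 | 3,4,5-tris(benzyloxy)-2-(U-yl)benzaldehyde | C(c9ccccc9)Oc1ccc2c(c1)O[C@H](c1cc(OCc9ccccc9)c(OCc9ccccc9)c(OCc9ccccc9)c1)[C@@H](OCc9ccccc9)[C@@H]2c1c(C=O)cc(OCc9ccccc9)c(OCc9ccccc9)c1OCc9ccccc9 | intermediate
24 | ethyl (E)-3-[3,4,5-tris(benzyloxy)-2-(U-yl)phenyl]acrylate | C(c9ccccc9)Oc1ccc2c(c1)O[C@H](c1cc(OCc9ccccc9)c(OCc9ccccc9)c(OCc9ccccc9)c1)[C@@H](OCc9ccccc9)[C@@H]2c1c(/C=C/C(=O)OCC)cc(OCc9ccccc9)c(OCc9ccccc9)c1OCc9ccccc9 | intermediate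
25 | (E)-3-[3,4,5-tris(benzyloxy)-2-(U-yl)phenyl]prop-2-en-1-ol | C(c9ccccc9)Oc1ccc2c(c1)O[C@H](c1cc(OCc9ccccc9)c(OCc9ccccc9)c(OCc9ccccc9)c1)[C@@H](OCc9ccccc9)[C@@H]2c1c(/C=C/CO)cc(OCc9ccccc9)c(OCc9ccccc9)c1OCc9ccccc9 | intermediate
26 | (E)-3-[3,4,5-tris(benzyloxy)-2-(U-yl)phenyl]allyl methyl carbonate | C(c9ccccc9)Oc1ccc2c(c1)O[C@H](c1cc(OCc9ccccc9)c(OCc9ccccc9)c(OCc9ccccc9)c1)[C@@H](OCc9ccccc9)[C@@H]2c1c(/C=C/COC(=O)OC)cc(OCc9ccccc9)c(OCc9ccccc9)c1OCc9ccccc9 | intermediate
27 | 2,4-dihydroxybenzaldehyde | O=Cc1ccc(O)cc1O | starting material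
28 | 4-(benzyloxy)-2-hydroxybenzaldehyde | O=Cc1ccc(OCc9ccccc9)cc1O | intermediate
29 | 5-(benzyloxy)-2-vinylphenol | C=Cc1ccc(OCc9ccccc9)cc1O | intermediate
30 | lithium 5-(benzyloxy)-2-vinylphenoxide | [Li+].[O-]c1cc(OCc9ccccc9)ccc1C=C | intermediate
31 | 4-(benzyloxy)-2-{(1S)-1-[3,4,5-tris(benzyloxy)-2-(U-yl)phenyl]allyloxy}-1-vinylbenzene | C(c9ccccc9)Oc1ccc2c(c1)O[C@H](c1cc(OCc9ccccc9)c(OCc9ccccc9)c(OCc9ccccc9)c1)[C@@H](OCc9ccccc9)[C@@H]2c1c([C@H](C=C)Oc3cc(OCc9ccccc9)ccc3C=C)cc(OCc9ccccc9)c(OCc9ccccc9)c1OCc9ccccc9 | intermediate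
32 | (2S)-7-(benzyloxy)-2-[3,4,5-tris(benzyloxy)-2-(U-yl)phenyl]-2H-chromene (key-step precursor) | C(c9ccccc9)Oc1ccc2c(c1)O[C@H](c1cc(OCc9ccccc9)c(OCc9ccccc9)c(OCc9ccccc9)c1)[C@@H](OCc9ccccc9)[C@@H]2c1c([C@H]2Oc3cc(OCc9ccccc9)ccc3C=C2)cc(OCc9ccccc9)c(OCc9ccccc9)c1OCc9ccccc9 | intermediate
33 | (2R,3S,4S)-7-(benzyloxy)-3,4-epoxy-2-[3,4,5-tris(benzyloxy)-2-(U-yl)phenyl]chroman (oxirane anti to ring E) | C(c9ccccc9)Oc1ccc2c(c1)O[C@H](c1cc(OCc9ccccc9)c(OCc9ccccc9)c(OCc9ccccc9)c1)[C@@H](OCc9ccccc9)[C@@H]2c1c([C@H]2Oc3cc(OCc9ccccc9)ccc3[C@@H]4O[C@H]24)cc(OCc9ccccc9)c(OCc9ccccc9)c1OCc9ccccc9 | intermediate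
34 | (2R,3S,4R)-7-(benzyloxy)-2-[3,4,5-tris(benzyloxy)-2-(U-yl)phenyl]chroman-3,4-diol (key-step product) | C(c9ccccc9)Oc1ccc2c(c1)O[C@H](c1cc(OCc9ccccc9)c(OCc9ccccc9)c(OCc9ccccc9)c1)[C@@H](OCc9ccccc9)[C@@H]2c1c([C@H]2Oc3cc(OCc9ccccc9)ccc3[C@@H](O)[C@@H]2O)cc(OCc9ccccc9)c(OCc9ccccc9)c1OCc9ccccc9 | intermediate
35 | (2R,3S,4R)-2-{3,4,5-trihydroxy-2-[(2R,3S,4S)-3,7-dihydroxy-2-(3,4,5-trihydroxyphenyl)chroman-4-yl]phenyl}chroman-3,4,7-triol | Oc1ccc2c(c1)O[C@H](c1cc(O)c(O)c(O)c1)[C@@H](O)[C@@H]2c1c([C@H]2Oc3cc(O)ccc3[C@@H](O)[C@@H]2O)cc(O)c(O)c1O | target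

Total step count: 22.
Longest linear sequence: 15 steps (1, 2, 3, 5, 10 to 16, 19 to 22). The branch from methyl gallate through steps 6 to 9 is equally long.

Steps most likely to fail

Step 19. The U unit on E-C1 crowds the allyl terminus. This may slow ionisation, divert the phenoxide to the unsubstituted terminus and weaken catalyst control at L-C2. Re-ionisation of the electron-rich branched ether may erode the configuration further.
The fallback sets out from aldehyde 23, obtained by running the MnO2 oxidation of 22 without the ylide, and rejoins the route at 31.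
- Vinylmagnesium bromide (THF, −78 °C) adds to 23 to give the (S)-allylic alcohol F1 together with its (R)-epimer F2. Because the U unit is a single enantiomer these are diastereomers, and they are separated by chromatography.
- The potassium alkoxide of F1 (KHMDS, THF–DMF) displaces fluoride from commercial 4-(benzyloxy)-2-fluorobenzaldehyde by SNAr. The carbinol C–O bond is not touched, so configuration is retained and the aryl ether aldehyde F3 results.
- Wittig methylenation of F3 with Ph3P=CH2 gives 31.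

Step 10. Enolisation of the flavanone, followed by β-elimination of the ring oxygen (ring opening to the chalcone), may outrun 1,2-addition of an aryl nucleophile that is substituted at both ortho positions.
The fallback sets out from 9 and 14 and rejoins the route at 18.
- Ketone 9 is converted without strong base (Tf2O, 2,6-di-tert-butyl-4-methylpyridine, CH2Cl2) into the enol triflate F4.
- Bromide 14 is converted (n-BuLi, then 2-isopropoxy-4,4,5,5-tetramethyl-1,3,2-dioxaborolane) into the pinacol boronate F5.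
- Suzuki–Miyaura coupling (Pd(OAc)2, SPhos, K3PO4, toluene–water) joins F4 and F5 directly to 18. The U-C4–E-C1 bond is then made by cross-coupling instead of carbonyl addition.

Step 22. Hydrogenolytic loss of the benzylic, para-oxygenated L-C4 hydroxyl may compete with the slow cleavage of the aliphatic benzyl ether on U-C3.
The fallback sets out from 34 and rejoins the route at 35.
- DDQ (dioxane, rt) oxidises only the electron-rich benzylic carbinol and gives the nonabenzyl (2R,3R)-dihydroflavonol F6.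
- The vinylogous-ester ketone of F6 tolerates H2 over Pd(OH)2/C, which gives the free phenolic dihydroflavonol F7.
- NaBH4 in ethanol reduces F7 to the 2,3-trans-3,4-trans diol 35, the established reduction of dihydroflavonols.
- The same detour absorbs any L-C4 epimer formed in step 21, since both epimers give the one ketone.

Further compounds
F1 | step 19 | (1S)-1-[3,4,5-tris(benzyloxy)-2-(U-yl)phenyl]prop-2-en-1-ol | C(c9ccccc9)Oc1ccc2c(c1)O[C@H](c1cc(OCc9ccccc9)c(OCc9ccccc9)c(OCc9ccccc9)c1)[C@@H](OCc9ccccc9)[C@@H]2c1c([C@H](C=C)O)cc(OCc9ccccc9)c(OCc9ccccc9)c1OCc9ccccc9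
F2 | step 19 | (1R)-1-[3,4,5-tris(benzyloxy)-2-(U-yl)phenyl]prop-2-en-1-ol | C(c9ccccc9)Oc1ccc2c(c1)O[C@H](c1cc(OCc9ccccc9)c(OCc9ccccc9)c(OCc9ccccc9)c1)[C@@H](OCc9ccccc9)[C@@H]2c1c([C@@H](C=C)O)cc(OCc9ccccc9)c(OCc9ccccc9)c1OCc9ccccc9
F3 | step 19 | 4-(benzyloxy)-2-{(1S)-1-[3,4,5-tris(benzyloxy)-2-(U-yl)phenyl]allyloxy}benzaldehyde | C(c9ccccc9)Oc1ccc2c(c1)O[C@H](c1cc(OCc9ccccc9)c(OCc9ccccc9)c(OCc9ccccc9)c1)[C@@H](OCc9ccccc9)[C@@H]2c1c([C@H](C=C)Oc3cc(OCc9ccccc9)ccc3C=O)cc(OCc9ccccc9)c(OCc9ccccc9)c1OCc9ccccc9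
F4 | step 10 | (2S)-7-(benzyloxy)-2-[3,4,5-tris(benzyloxy)phenyl]-2H-chromen-4-yl trifluoromethanesulfonate | C(c9ccccc9)Oc1ccc2c(c1)O[C@H](c1cc(OCc9ccccc9)c(OCc9ccccc9)c(OCc9ccccc9)c1)C=C2OS(=O)(=O)C(F)(F)F
F5 | step 10 | 2-{2,3,4-tris(benzyloxy)-6-[(triisopropylsilyloxy)methyl]phenyl}-4,4,5,5-tetramethyl-1,3,2-dioxaborolane | CC1(C)OB(OC1(C)C)c1c(CO[Si](C(C)C)(C(C)C)C(C)C)cc(OCc9ccccc9)c(OCc9ccccc9)c1OCc9ccccc9
F6 | step 22 | (2R,3R)-7-(benzyloxy)-3-hydroxy-2-[3,4,5-tris(benzyloxy)-2-(U-yl)phenyl]chroman-4-one | C(c9ccccc9)Oc1ccc2c(c1)O[C@H](c1cc(OCc9ccccc9)c(OCc9ccccc9)c(OCc9ccccc9)c1)[C@@H](OCc9ccccc9)[C@@H]2c1c([C@H]2Oc3cc(OCc9ccccc9)ccc3C(=O)[C@@H]2O)cc(OCc9ccccc9)c(OCc9ccccc9)c1OCc9ccccc9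
F7 | step 22 | (2R,3R)-3,7-dihydroxy-2-{3,4,5-trihydroxy-2-[(2R,3S,4S)-3,7-dihydroxy-2-(3,4,5-trihydroxyphenyl)chroman-4-yl]phenyl}chroman-4-one | Oc1ccc2c(c1)O[C@H](c1cc(O)c(O)c(O)c1)[C@@H](O)[C@@H]2c1c([C@H]2Oc3cc(O)ccc3C(=O)[C@@H]2O)cc(O)c(O)c1O
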